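**Retrosynthetic overview**

1. Feature: in isochroman-1-one numbering (C1=O, O2, C3, C4; side chain C1′H(CO2H)–C2′H2–C3′O2H) the chain from the carboxyl carbon on C3 through C3, C4, C1′ and C2′ to the C3′ carboxyl carbon is six carbons long with an acid at each end. Tied end to end it is a cyclohexene on which O2, the aryl ring and the C1′ carboxyl alternate up/down/up.
2. Last disconnection: both terminal CO2H groups come from a ring CH=CH (oxidative cleavage), and the C1′ acid from an N-acyl oxazolidinone.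
3. Key disconnection: C3–C4 and C1′–C2′ by an intramolecular Diels–Alder reaction of an (E)-buta-1,3-dienyl benzoate with an ortho (E)-enoyl imide on one tri-O-benzylgallate ring.
4. Precursor: dienyl ester from the aroyl chloride and the dienolate of crotonaldehyde; enoyl imide by Heck coupling of a 2-bromo tert-butyl ester with 3-acryloyl-oxazolidin-2-one; the arene is bought as 3,4,5-tris(benzyloxy)benzoic acid.
5. Ring order: arene (bought), then lactone ring and cyclohexene together in one step, then the cyclohexene is cleaved again.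

Key step: step 6

Remark: the target is (3S,4S,1′S) as read from its SMILES. H-3/H-4 are trans, which is the trans ring fusion of the cycloadduct.

Assumption: 3,4,5-tris(benzyloxy)benzoic acid (tri-O-benzylgallic acid) is a catalogue compound and is bought as such.

**Step 1**
Reactants: 1 3,4,5-tris(benzyloxy)benzoic acid
Product: 2 tert-butyl 3,4,5-tris(benzyloxy)benzoate
Conditions: Me2NCH(Ot-Bu)2 (4 equiv), toluene, 85 °C
Reagents that add atoms: N,N-dimethylformamide di-tert-butyl acetal, CN(C)C(OC(C)(C)C)OC(C)(C)C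
Why: O-alkylation of the carboxylic acid by the formamide acetal gives the tert-butyl ester under neutral conditions that leave the benzyl ethers alone.

**Step 2**
Reactants: 2 tert-butyl 3,4,5-tris(benzyloxy)benzoate
Product: 3 tert-butyl 3,4,5-tris(benzyloxy)-2-bromobenzoate
Conditions: NBS (1.05 equiv), DMF, 0 °C → rt, dark
Reagents that add atoms: N-bromosuccinimide, O=C1CCC(=O)N1Br
Why: Electrophilic aromatic bromination should take one of the two equivalent free ring positions (ortho and para to benzyloxy groups), and the first bromine deactivates and crowds the ring against a second.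

**Step 3**
Reactants: 3 tert-butyl 3,4,5-tris(benzyloxy)-2-bromobenzoate; 4 3-acryloyl-1,3-oxazolidin-2-one
Product: 5 tert-butyl 3,4,5-tris(benzyloxy)-2-[(E)-3-oxo-3-(2-oxo-1,3-oxazolidin-3-yl)prop-1-en-1-yl]benzoate
Conditions: Pd2(dba)3 (2.5 mol%), [(t-Bu)3PH]BF4 (10 mol%), Cy2NMe, BHT (cat.), 1,4-dioxane, 80 °C
Reagents that add atoms: none
Why: Mizoroki–Heck reaction, in which the bulky electron-rich phosphine allows oxidative addition of the congested bromide, and syn insertion at the terminal alkene carbon followed by syn β-hydride elimination gives the E-alkene.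

**Step 4**
Reactants: 5 tert-butyl 3,4,5-tris(benzyloxy)-2-[(E)-3-oxo-3-(2-oxo-1,3-oxazolidin-3-yl)prop-1-en-1-yl]benzoate
Product: 6 3,4,5-tris(benzyloxy)-2-[(E)-3-oxo-3-(2-oxo-1,3-oxazolidin-3-yl)prop-1-en-1-yl]benzoic acid
Conditions: TFA/CH2Cl2 (1:4), 0 °C → rt; co-evaporation with toluene, no base, used at once
Reagents that add atoms: none
Why: Acidolysis of the tert-butyl ester with loss of isobutene spares the imide and the aryl benzyl ethers, and the acid is never exposed to base because its carboxylate could add to the enoyl imide (oxa-Michael closure to a phthalide).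

**Step 5**
Reactants: 6 3,4,5-tris(benzyloxy)-2-[(E)-3-oxo-3-(2-oxo-1,3-oxazolidin-3-yl)prop-1-en-1-yl]benzoic acid; 7 (E)-crotonaldehyde
Product: 10 (E)-buta-1,3-dien-1-yl 3,4,5-tris(benzyloxy)-2-[(E)-3-oxo-3-(2-oxo-1,3-oxazolidin-3-yl)prop-1-en-1-yl]benzoate, via acid chloride 8 (not isolated), via potassium dienolate 9 (not isolated)
Conditions: (COCl)2, DMF (cat.), CH2Cl2, 0 °C → rt, evaporate; separately 7 (1.3 equiv), KOt-Bu (1.2 equiv), THF, −78 °C; dienolate added to 8 in THF, −78 °C; cold pH 7 buffer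
Reagents that add atoms: none
Why: The acid chloride forms through the chloroiminium catalyst, and the potassium dienolate from γ-deprotonation of crotonaldehyde is acylated on oxygen (chiefly E) by the acid chloride much faster than it can attack the imide, the inverse addition keeping base away from the enoyl imide.

**Step 6**
Reactants: 10 (E)-buta-1,3-dien-1-yl 3,4,5-tris(benzyloxy)-2-[(E)-3-oxo-3-(2-oxo-1,3-oxazolidin-3-yl)prop-1-en-1-yl]benzoate
Product: 11 3-{[(1S,4aR,10bS)-8,9,10-tris(benzyloxy)-6-oxo-1,2,4a,10b-tetrahydro-6H-benzo[c]chromen-1-yl]carbonyl}-1,3-oxazolidin-2-one (trans ring fusion; H-1 and H-10b anti)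
Conditions: [Cu((R,R)-t-Bu-box)](SbF6)2 (15 mol%, from CuCl2, ligand, AgSbF6), CH2Cl2 (0.02 M), rt, then 40 °C if slow
Reagents that add atoms: none
Why: The imide chelates Cu(II) through both carbonyl oxygens, which fixes the enoyl group s-cis and lowers its LUMO, and the tethered (E)-dienyl ester adds across it in a concerted, asynchronous [4+2] cycloaddition in which the oxygen-bearing diene terminus bonds to the aryl-bearing carbon (C3–C4) and the CH2 terminus to the imide α-carbon (C1′–C2′). The closest known reaction is the Cu(II)–t-Bu-box-catalysed intramolecular Diels–Alder reaction of (E,E)-trienimides with all-carbon tethers, applied here to a molecule whose tether is an aryl ester joined to the diene through oxygen. The lactone closes as the tether ring (six-membered, through the C3–C4 bond, with the ester in its s-cis rotamer and the arene turned out of the enoyl plane, as its two ortho substituents already force), and the cyclohexene closes as the cycloadduct ring. C4 and C1′ become trans because the dienophile is E, and C3 becomes trans to C4 (trans ring fusion, oxygen cis to the acyl group) because the diene is E and the chelated imide sits endo while the aryl tether sits exo. The absolute configuration follows from the ligand: in the square-planar chelate model the tert-butyl group of the (R,R)-ligand covers the Cα-Re face, so the diene should add to the Cα-Si face and give 1′S (to be confirmed on the first adduct, the (S,S)-ligand being used if the sense is the opposite). The step needs endo over exo, one enantioface and a regiochemistry that the tether imposes against the weak ortho preference of the acyloxy diene; two-point activation and the intramolecular setting are relied on for all three, and any (Z)-dienyl ester stays behind because it reaches the s-cis diene geometry only with difficulty.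

**Step 7**
Reactants: 11 3-{[(1S,4aR,10bS)-8,9,10-tris(benzyloxy)-6-oxo-1,2,4a,10b-tetrahydro-6H-benzo[c]chromen-1-yl]carbonyl}-1,3-oxazolidin-2-one
Product: 13 (1S,4aR,10bS)-8,9,10-tris(benzyloxy)-6-oxo-1,2,4a,10b-tetrahydro-6H-benzo[c]chromene-1-carboxylic acid, via peroxy acid 12 (not isolated)
Conditions: LiOH·H2O (2 equiv), 30% H2O2 (5 equiv), THF/H2O (3:1), 0 °C; aq. Na2SO3; then 1 M HCl to pH 2
Reagents that add atoms: hydrogen peroxide, OO
Why: Lithium hydroperoxide cleavage of the N-acyl oxazolidinone, in which the nucleophilic, weakly basic hydroperoxide attacks the exocyclic imide carbonyl in preference to the less electrophilic benzoate-type lactone, sulfite reduces the peroxy acid, no stereocentre is touched, and a lactone that opened should close again on acidification.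

**Step 8**
Reactants: 13 (1S,4aR,10bS)-8,9,10-tris(benzyloxy)-6-oxo-1,2,4a,10b-tetrahydro-6H-benzo[c]chromene-1-carboxylic acid
Product: 16 (2S)-2-[(3S,4S)-5,6,7-tris(benzyloxy)-3-carboxy-1-oxo-3,4-dihydro-1H-isochromen-4-yl]butanedioic acid (tri-O-benzylchebulic acid), via ozonide 14 (not isolated), via dialdehyde 15 (not isolated)
Conditions: O3/O2, CH2Cl2, −78 °C (Sudan Red 7B end point); Me2S, −78 °C → rt, evaporate; then NaClO2, NaH2PO4, 2-methyl-2-butene, t-BuOH/H2O, rt
Reagents that add atoms: ozone, [O-][O+]=O; sodium chlorite, [Na+].[O-]Cl=O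
Why: Ozonolysis (1,3-dipolar cycloaddition and Criegee rearrangement) of the only alkene is much faster than attack on benzyl ethers when stopped at the indicator end point, sulfide reduction gives the dialdehyde, and buffered, scavenged Pinnick oxidation turns both aldehydes into acids without epimerising C3.

**Step 9**
Reactants: 16 (2S)-2-[(3S,4S)-5,6,7-tris(benzyloxy)-3-carboxy-1-oxo-3,4-dihydro-1H-isochromen-4-yl]butanedioic acid
Product: 17 chebulic acid [(2S)-2-[(3S,4S)-3-carboxy-5,6,7-trihydroxy-1-oxo-3,4-dihydro-1H-isochromen-4-yl]butanedioic acid]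
Conditions: H2 (1 atm), 10% Pd/C, THF/H2O (9:1), rt; filtration, lyophilisation
Reagents that add atoms: none
Why: Hydrogenolysis of the three aryl benzyl ethers over palladium, with no benzylic C–O bond in the lactone and no other reducible group, so the three stereocentres are untouched.

**Compound list**

1 | 3,4,5-tris(benzyloxy)benzoic acid | O=C(O)c1cc(OCc2ccccc2)c(OCc2ccccc2)c(OCc2ccccc2)c1 | starting material
2 | tert-butyl 3,4,5-tris(benzyloxy)benzoate | CC(C)(C)OC(=O)c1cc(OCc2ccccc2)c(OCc2ccccc2)c(OCc2ccccc2)c1 | intermediate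
3 | tert-butyl 3,4,5-tris(benzyloxy)-2-bromobenzoate | CC(C)(C)OC(=O)c1cc(OCc2ccccc2)c(OCc2ccccc2)c(OCc2ccccc2)c1Br | intermediate
4 | 3-acryloyl-1,3-oxazolidin-2-one | C=CC(=O)N1CCOC1=O | starting material
5 | tert-butyl 3,4,5-tris(benzyloxy)-2-[(E)-3-oxo-3-(2-oxo-1,3-oxazolidin-3-yl)prop-1-en-1-yl]benzoate | CC(C)(C)OC(=O)c1cc(OCc2ccccc2)c(OCc2ccccc2)c(OCc2ccccc2)c1/C=C/C(=O)N1CCOC1=O | intermediate
6 | 3,4,5-tris(benzyloxy)-2-[(E)-3-oxo-3-(2-oxo-1,3-oxazolidin-3-yl)prop-1-en-1-yl]benzoic acid | O=C(O)c1cc(OCc2ccccc2)c(OCc2ccccc2)c(OCc2ccccc2)c1/C=C/C(=O)N1CCOC1=O | intermediate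
7 | (E)-crotonaldehyde | C/C=C/C=O | starting material
8 | 3,4,5-tris(benzyloxy)-2-[(E)-3-oxo-3-(2-oxo-1,3-oxazolidin-3-yl)prop-1-en-1-yl]benzoyl chloride | O=C(Cl)c1cc(OCc2ccccc2)c(OCc2ccccc2)c(OCc2ccccc2)c1/C=C/C(=O)N1CCOC1=O | intermediate (not isolated)
9 | potassium (E)-buta-1,3-dien-1-olate | C=C/C=C/[O-].[K+] | intermediate (not isolated)
10 | (E)-buta-1,3-dien-1-yl 3,4,5-tris(benzyloxy)-2-[(E)-3-oxo-3-(2-oxo-1,3-oxazolidin-3-yl)prop-1-en-1-yl]benzoate | C=C/C=C/OC(=O)c1cc(OCc2ccccc2)c(OCc2ccccc2)c(OCc2ccccc2)c1/C=C/C(=O)N1CCOC1=O | intermediate (key-step precursor)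
11 | 3-{[(1S,4aR,10bS)-8,9,10-tris(benzyloxy)-6-oxo-1,2,4a,10b-tetrahydro-6H-benzo[c]chromen-1-yl]carbonyl}-1,3-oxazolidin-2-one | C1[C@H](C(=O)N2CCOC2=O)[C@H]3c4c(cc(OCc5ccccc5)c(OCc5ccccc5)c4OCc5ccccc5)C(=O)O[C@@H]3C=C1 | intermediate (key-step product)
12 | (1S,4aR,10bS)-8,9,10-tris(benzyloxy)-6-oxo-1,2,4a,10b-tetrahydro-6H-benzo[c]chromene-1-carboperoxoic acid | C1[C@H](C(=O)OO)[C@H]3c4c(cc(OCc5ccccc5)c(OCc5ccccc5)c4OCc5ccccc5)C(=O)O[C@@H]3C=C1 | intermediate (not isolated)
13 | (1S,4aR,10bS)-8,9,10-tris(benzyloxy)-6-oxo-1,2,4a,10b-tetrahydro-6H-benzo[c]chromene-1-carboxylic acid | C1[C@H](C(=O)O)[C@H]3c4c(cc(OCc5ccccc5)c(OCc5ccccc5)c4OCc5ccccc5)C(=O)O[C@@H]3C=C1 | intermediate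
14 | secondary ozonide of 13 (1,2,4-trioxolane across the former C3=C4 of the benzo[c]chromene; the two acetal carbons undefined, mixture) | C1[C@H](C(=O)O)[C@H]3c4c(cc(OCc5ccccc5)c(OCc5ccccc5)c4OCc5ccccc5)C(=O)O[C@@H]3C6OOC1O6 | intermediate (not isolated)
15 | (2S)-4-oxo-2-[(3S,4S)-5,6,7-tris(benzyloxy)-3-formyl-1-oxo-3,4-dihydro-1H-isochromen-4-yl]butanoic acid | O=CC[C@H](C(=O)O)[C@H]1c2c(cc(OCc3ccccc3)c(OCc3ccccc3)c2OCc3ccccc3)C(=O)O[C@@H]1C=O | intermediate (not isolated)
16 | (2S)-2-[(3S,4S)-5,6,7-tris(benzyloxy)-3-carboxy-1-oxo-3,4-dihydro-1H-isochromen-4-yl]butanedioic acid | O=C(O)C[C@H](C(=O)O)[C@H]1c2c(cc(OCc3ccccc3)c(OCc3ccccc3)c2OCc3ccccc3)C(=O)O[C@@H]1C(=O)O | intermediate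
17 | chebulic acid | O=C(O)C[C@H](C(=O)O)[C@H]1c2c(cc(O)c(O)c2O)C(=O)O[C@@H]1C(=O)O | target

**Step count and risks**

Total step count: 9. Longest linear sequence: 9 steps (1 → 17); 4 and 7 enter as bought.

**Most likely to fail, 1: step 6.** The chelate may turn over too slowly, because the ester must rotate into its s-cis form and the congested β-aryl imide binds poorly next to the tert-butyl group. An uncatalysed cyclisation on warming would then erode both the enantiomer ratio and the endo/exo ratio. The fallback moves stereocontrol into the substrate and uses a stronger, stoichiometric activator. Setting out from 3, Heck coupling as in step 3 with (S)-3-acryloyl-4-benzyl-1,3-oxazolidin-2-one F1 (made from (S)-4-benzyl-1,3-oxazolidin-2-one, n-BuLi and acryloyl chloride) should give tert-butyl 3,4,5-tris(benzyloxy)-2-{(E)-3-[(4S)-4-benzyl-2-oxo-1,3-oxazolidin-3-yl]-3-oxoprop-1-en-1-yl}benzoate F2. TFA should give the corresponding benzoic acid F3, oxalyl chloride its acid chloride F4, and acylation of dienolate 9 the (E)-buta-1,3-dienyl ester F5. Me2AlCl (1.4 equiv, CH2Cl2, −30 → 0 °C) forms a cationic aluminium chelate in which the benzyl group of the auxiliary covers the Cα-Re face, so the endo cyclisation should give the (4S)-4-benzyl analogue of the cycloadduct F6. If the Lewis acid is not tolerated, heating F5 in toluene and separating the diastereomeric adducts by chromatography serves the same end. LiOH/H2O2 as in step 7 removes the auxiliary through 12 and the route is rejoined at 13.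

**Most likely to fail, 2: step 5.** The free acid may close onto the enoyl imide before or during activation, the dienolate or residual tert-butoxide may attack the imide, and the enolate geometry may erode to an E/Z mixture. The fallback avoids any strong base. Setting out from 6, DAST (CH2Cl2, 0 °C, no base) should give 3,4,5-tris(benzyloxy)-2-[(E)-3-oxo-3-(2-oxo-1,3-oxazolidin-3-yl)prop-1-en-1-yl]benzoyl fluoride F7. Fluoride-catalysed O-acylation (TBAF 5 mol%, THF, 0 °C) of commercial (E)-1-(trimethylsilyloxy)buta-1,3-diene with F7 transfers the dienyl oxygen with its geometry intact and returns to the route at 10.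

**Most likely to fail, 3: step 3.** The acryloyl imide may polymerise or be degraded by base and palladium hydride at 80 °C before the congested aryl–palladium species inserts. The fallback exposes only a robust acceptor to the coupling and makes the imide afterwards. Setting out from 3, Heck coupling with acrylic acid (Pd(OAc)2, P(o-tol)3, Et3N, DMF, 100 °C) should give (E)-3-[2,3,4-tris(benzyloxy)-6-(tert-butoxycarbonyl)phenyl]prop-2-enoic acid F8. Pivaloyl chloride/Et3N (THF, −20 °C) converts it into its mixed pivalic anhydride F9, and N-acylation of oxazolidin-2-one with F9 (LiCl, Et3N, rt) returns to the route at 5.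

**Further compounds**

F1 | step 6 | (S)-3-acryloyl-4-benzyl-1,3-oxazolidin-2-one | C=CC(=O)N1[C@@H](Cc2ccccc2)COC1=O
F2 | step 6 | tert-butyl 3,4,5-tris(benzyloxy)-2-{(E)-3-[(4S)-4-benzyl-2-oxo-1,3-oxazolidin-3-yl]-3-oxoprop-1-en-1-yl}benzoate | CC(C)(C)OC(=O)c1cc(OCc2ccccc2)c(OCc2ccccc2)c(OCc2ccccc2)c1/C=C/C(=O)N1[C@@H](Cc2ccccc2)COC1=O
F3 | step 6 | 3,4,5-tris(benzyloxy)-2-{(E)-3-[(4S)-4-benzyl-2-oxo-1,3-oxazolidin-3-yl]-3-oxoprop-1-en-1-yl}benzoic acid | O=C(O)c1cc(OCc2ccccc2)c(OCc2ccccc2)c(OCc2ccccc2)c1/C=C/C(=O)N1[C@@H](Cc2ccccc2)COC1=O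
F4 | step 6 | 3,4,5-tris(benzyloxy)-2-{(E)-3-[(4S)-4-benzyl-2-oxo-1,3-oxazolidin-3-yl]-3-oxoprop-1-en-1-yl}benzoyl chloride | O=C(Cl)c1cc(OCc2ccccc2)c(OCc2ccccc2)c(OCc2ccccc2)c1/C=C/C(=O)N1[C@@H](Cc2ccccc2)COC1=O
F5 | step 6 | (E)-buta-1,3-dien-1-yl 3,4,5-tris(benzyloxy)-2-{(E)-3-[(4S)-4-benzyl-2-oxo-1,3-oxazolidin-3-yl]-3-oxoprop-1-en-1-yl}benzoate | C=C/C=C/OC(=O)c1cc(OCc2ccccc2)c(OCc2ccccc2)c(OCc2ccccc2)c1/C=C/C(=O)N1[C@@H](Cc2ccccc2)COC1=O
F6 | step 6 | (4S)-4-benzyl-3-{[(1S,4aR,10bS)-8,9,10-tris(benzyloxy)-6-oxo-1,2,4a,10b-tetrahydro-6H-benzo[c]chromen-1-yl]carbonyl}-1,3-oxazolidin-2-one | C1[C@H](C(=O)N2[C@@H](Cc6ccccc6)COC2=O)[C@H]3c4c(cc(OCc5ccccc5)c(OCc5ccccc5)c4OCc5ccccc5)C(=O)O[C@@H]3C=C1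
F7 | step 5 | 3,4,5-tris(benzyloxy)-2-[(E)-3-oxo-3-(2-oxo-1,3-oxazolidin-3-yl)prop-1-en-1-yl]benzoyl fluoride | O=C(F)c1cc(OCc2ccccc2)c(OCc2ccccc2)c(OCc2ccccc2)c1/C=C/C(=O)N1CCOC1=O
F8 | step 3 | (E)-3-[2,3,4-tris(benzyloxy)-6-(tert-butoxycarbonyl)phenyl]prop-2-enoic acid | CC(C)(C)OC(=O)c1cc(OCc2ccccc2)c(OCc2ccccc2)c(OCc2ccccc2)c1/C=C/C(=O)O
F9 | step 3 | (E)-3-[2,3,4-tris(benzyloxy)-6-(tert-butoxycarbonyl)phenyl]prop-2-enoic pivalic anhydride | CC(C)(C)OC(=O)c1cc(OCc2ccccc2)c(OCc2ccccc2)c(OCc2ccccc2)c1/C=C/C(=O)OC(=O)C(C)(C)C
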